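## Retrosynthetic overview

- **Feature the strategy rests on:** in the acylphloroglucinol ring (ring D), the three C–OH carbons alternate with the C–H, C‑acyl and C‑flavanyl carbons. This is the oxygen pattern of a linear 3,5,7‑triketo ester. Ester C1 and chain C2–C6 are the six ring atoms, chain C7 is the nonanoyl carbonyl, and chain C2 is the carbon bonded to flavan C4.
- **Ring D disconnection:** ring D is opened at the bond between the acyl‑bearing carbon (chain C6) and the C–OH carbon that lies between it and the flavanyl carbon (ester C1). In the forward sense this is an intramolecular Claisen condensation. The benzyl ethers on the 7‑ and 4'‑oxygens come off last.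
- **Chain disconnection:** the triketo ester is cut at C6–C7, C4–C5 and C2–C3, which are three enolate acylations by Weinreb amides. This leads back to the 2,4‑cis‑flavan‑4‑ylacetate.
- **Stereocentres:** flavan C4 comes from a Reformatsky addition to the (2S)‑flavanone followed by a face‑selective ionic deoxygenation. C2 comes from an enantioselective arylboronic acid addition to 7‑benzyloxychromone.
- **Ring order:** rings A and C are bought in the chromone, ring B is attached in step 2, and ring D is built last in step 9.

Key step: step 9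

Assumption: the facial sense of the pyridine‑oxazoline/palladium addition to chromones is taken to follow that known for cyclic enones, which calls for the (R)‑ligand to reach 2S; if the sense is opposite, the (S)‑ligand is used and nothing else changes.

## Route

Step 1
Reactants: 1 7-hydroxy-4H-chromen-4-one
Product: 2 7-(benzyloxy)-4H-chromen-4-one
Conditions: BnBr, K2CO3, acetone, reflux
Reagents that add atoms: benzyl bromide, BrCc1ccccc1
Why: Williamson ether synthesis, in which the acidic 7‑OH (a vinylogous acid through the pyranone carbonyl) is alkylated under carbonate conditions too mild to open the pyranone ring, and no stereocentre is involved.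

Step 2
Reactants: 2 7-(benzyloxy)-4H-chromen-4-one; 3 4-(benzyloxy)phenylboronic acid
Product: 4 (2S)-7-(benzyloxy)-2-[4-(benzyloxy)phenyl]chroman-4-one
Conditions: Pd(OCOCF3)2 (5 mol %), (R)-4-tert-butyl-2-(pyridin-2-yl)-4,5-dihydrooxazole (6 mol %), NH4PF6 (30 mol %), H2O, ClCH2CH2Cl, 60 °C
Reagents that add atoms: none
Why: Palladium‑catalysed asymmetric conjugate addition of an arylboronic acid to a chromone, a known entry to flavanones, in which the cationic aryl‑palladium complex of the chiral ligand inserts the C2=C3 bond on one enantioface and so sets C2 as S, while near‑neutral protonolysis avoids the retro‑oxa‑Michael opening that would racemise the flavanone, and one recrystallisation should raise the enantiomeric purity.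

Step 3
Reactants: 4 (2S)-7-(benzyloxy)-2-[4-(benzyloxy)phenyl]chroman-4-one; 5 methyl bromoacetate
Product: 7 methyl 2-{(2S)-7-(benzyloxy)-2-[4-(benzyloxy)phenyl]-4-hydroxychroman-4-yl}acetate (C4 epimers), via bromozinc ester enolate 6 (not isolated)
Conditions: Zn dust, cat. Me3SiCl, THF, 45 °C; then 4, THF, 25–50 °C; aq. NH4Cl
Reagents that add atoms: none
Why: Reformatsky reaction, in which the weakly basic zinc enolate adds to the C4 ketone without enolising it, so the base‑labile C2 centre is kept, and the configuration of the new carbinol carbon does not matter because step 4 makes C4 planar again.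

Step 4
Reactants: 7 methyl 2-{(2S)-7-(benzyloxy)-2-[4-(benzyloxy)phenyl]-4-hydroxychroman-4-yl}acetate
Product: 8 methyl 2-{(2S,4R)-7-(benzyloxy)-2-[4-(benzyloxy)phenyl]chroman-4-yl}acetate
Conditions: Et3SiH (excess), CF3CO2H, CH2Cl2, −40 → 0 °C
Reagents that add atoms: none
Why: Ionic hydrogenation of a tertiary benzylic alcohol, in which acid ionises C4–OH to a cation stabilised by O1 and the 7‑benzyloxy group and the silane delivers hydride along the pseudo‑axial line on the face that carries the axial C2–H of the half‑chair with ring B equatorial (the face hydride reagents also take on flavanones), which places the acetate arm cis to ring B (4R) and spares the benzyl ethers that catalytic hydrogenation of a derived alkene would endanger.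

Step 5
Reactants: 8 methyl 2-{(2S,4R)-7-(benzyloxy)-2-[4-(benzyloxy)phenyl]chroman-4-yl}acetate
Product: 10 methyl 2-{(2S,4R)-7-(benzyloxy)-2-[4-(benzyloxy)phenyl]chroman-4-yl}-3-oxobutanoate (epimers at chain C2), via lithium enolate 9 (not isolated)
Conditions: LiN(iPr)2 (1.1 equiv), THF, −78 °C; MeC(O)N(OMe)Me, −78 → −20 °C; AcOH
Reagents that add atoms: N-methoxy-N-methylacetamide, CON(C)C(C)=O
Why: Crossed Claisen acylation of a lithium ester enolate by a Weinreb amide, in which the chelated tetrahedral adduct holds until the quench so that the acidic β‑keto ester cannot protonate unreacted enolate, and the new chain C2 centre is labile and is erased in step 9.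

Step 6
Reactants: 10 methyl 2-{(2S,4R)-7-(benzyloxy)-2-[4-(benzyloxy)phenyl]chroman-4-yl}-3-oxobutanoate
Product: 12 methyl 2-{(2S,4R)-7-(benzyloxy)-2-[4-(benzyloxy)phenyl]chroman-4-yl}-3,5-dioxohexanoate (epimers at chain C2), via dilithio dianion 11 (not isolated)
Conditions: LiN(iPr)2 (2.2 equiv), THF, −78 → 0 °C; MeC(O)N(OMe)Me, −78 → −20 °C; AcOH
Reagents that add atoms: N-methoxy-N-methylacetamide, CON(C)C(C)=O
Why: γ‑Acylation of a β‑keto ester dianion by a Weinreb amide, in which the terminal C4 carbanion of the C2,C4‑dianion is far more nucleophilic than the delocalised and hindered C2 site, so the acetyl group should enter at C4 only, and the chelated adduct again defers release of the more acidic 1,3‑diketone until the quench.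

Step 7
Reactants: 13 9-phenylnonanoic acid
Product: 15 N-methoxy-N-methyl-9-phenylnonanamide, via acyl imidazolide 14 (not isolated)
Conditions: CDI, CH2Cl2, 25 °C; then MeNHOMe·HCl, 25 °C
Reagents that add atoms: N,O-dimethylhydroxylamine hydrochloride, CNOC.Cl; 1,1'-carbonyldiimidazole, O=C(n1ccnc1)n1ccnc1 (imidazolyl group of 14 only)
Why: Amide coupling through an acyl imidazolide, in which CDI activates the acid with loss of CO2 and the hydroxylamine salt then displaces imidazole to give the Weinreb amide that serves as a mono‑acylating agent in step 8.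

Step 8
Reactants: 12 methyl 2-{(2S,4R)-7-(benzyloxy)-2-[4-(benzyloxy)phenyl]chroman-4-yl}-3,5-dioxohexanoate; 15 N-methoxy-N-methyl-9-phenylnonanamide
Product: 17 methyl 2-{(2S,4R)-7-(benzyloxy)-2-[4-(benzyloxy)phenyl]chroman-4-yl}-3,5,7-trioxo-15-phenylpentadecanoate (epimers at chain C2), via trilithio trianion 16 (not isolated)
Conditions: LiN(iPr)2 (3.2 equiv), THF, −78 → 0 °C; 15, −78 → −10 °C; AcOH, −78 °C; used after a short extractive work-up
Reagents that add atoms: none
Why: Terminal acylation of a 3,5‑dioxo ester trianion by a Weinreb amide, in which the base removes C4–H, C2–H and finally one C6–H, the last‑formed and least delocalised C6 carbanion is the most nucleophilic site, enolisation of the keto ester end shields the ester from attack, and the chelated adduct releases the triketo ester only on the cold acidic quench.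

Step 9
Reactants: 17 methyl 2-{(2S,4R)-7-(benzyloxy)-2-[4-(benzyloxy)phenyl]chroman-4-yl}-3,5,7-trioxo-15-phenylpentadecanoate
Product: 19 1-{3-[(2S,4S)-7-(benzyloxy)-2-[4-(benzyloxy)phenyl]chroman-4-yl]-2,4,6-trihydroxyphenyl}-9-phenylnonan-1-one, via cyclohexanetrione tautomer 18 (not isolated)
Conditions: Mg(OMe)2 (5 equiv), MeOH–THF, 60 °C; cold 1 M HCl
Reagents that add atoms: none
Why: Mg(OMe)2 turns 17 into magnesium‑chelated enolates that fold the chain, the C5/C7 diketonate making C6 the carbon nucleophile while magnesium held by the C1/C3 keto ester pair polarises the ester carbonyl, so that C6 adds to C1, methoxide leaves, and trione 18 enolises three times to the arene, whose phenolate is the thermodynamic sink. The closest known reaction is the biomimetic Claisen (Dieckmann‑type) cyclisation of 3,5,7‑triketo esters, and of the 2‑pyranones derived from them, to acylphloroglucinols with magnesium methoxide or methanolic hydroxide, applied here to a member of that class bearing a secondary alkyl group on C2. The one ring closes in the 6‑exo‑trig mode (ring atoms C1 to C6, the attacked carbonyl oxygen outside the ring) and one C–C bond is formed. No stereocentre is created, since the epimeric chain C2 becomes an sp2 ring carbon, and flavan C2 and C4 carry no acidic hydrogen and, with the 4'‑oxygen benzylated, cannot open through a quinone methide. The step needs Claisen closure to prevail over aldol closure and lactonisation: the aldol of C2 onto C7 would leave C2 quaternary, cannot dehydrate to an arene and therefore reverts, the 4‑hydroxy‑2‑pyranone from attack of the C5 enol oxygen on C1 is reopened by methoxide, and C8 is not activated enough to compete as a nucleophile. The alkyl group on C2 also lowers the acidity of C2–H, so a larger share of the polyenolate keeps the ester end un‑enolised and electrophilic.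

Step 10
Reactants: 19 1-{3-[(2S,4S)-7-(benzyloxy)-2-[4-(benzyloxy)phenyl]chroman-4-yl]-2,4,6-trihydroxyphenyl}-9-phenylnonan-1-one
Product: 20 1-{2,4,6-trihydroxy-3-[(2S,4S)-7-hydroxy-2-(4-hydroxyphenyl)chroman-4-yl]phenyl}-9-phenylnonan-1-one (CNP0175574.4)
Conditions: H2 (1 atm), 10% Pd/C, EtOAc–MeOH, 25 °C
Reagents that add atoms: none
Why: Catalytic hydrogenolysis of two aryl benzyl ethers under neutral conditions, in which the O–CH2Ph bonds are cleaved much faster than the ring C2–O1 bond of a flavan, the hydrogen‑bonded aryl ketone is not reduced at one atmosphere, and no acid or base is present that could disturb C2 or C4, so the uptake is simply stopped after two equivalents.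

## Compound list

1 | 7-hydroxy-4H-chromen-4-one | O=c1ccoc2cc(O)ccc12 | starting material
2 | 7-(benzyloxy)-4H-chromen-4-one | O=c1ccoc2cc(OCc3ccccc3)ccc12 | intermediate
3 | 4-(benzyloxy)phenylboronic acid | OB(O)c1ccc(OCc2ccccc2)cc1 | starting material
4 | (2S)-7-(benzyloxy)-2-[4-(benzyloxy)phenyl]chroman-4-one | O=C1C[C@@H](c2ccc(OCc3ccccc3)cc2)Oc2cc(OCc3ccccc3)ccc21 | intermediate
5 | methyl bromoacetate | COC(=O)CBr | starting material
6 | bromozinc enolate of methyl acetate (Reformatsky reagent) | COC(=O)C[Zn]Br | intermediate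
7 | methyl 2-{(2S)-7-(benzyloxy)-2-[4-(benzyloxy)phenyl]-4-hydroxychroman-4-yl}acetate, C4 epimers | COC(=O)CC1(O)C[C@@H](c2ccc(OCc3ccccc3)cc2)Oc2cc(OCc3ccccc3)ccc21 | intermediate
8 | methyl 2-{(2S,4R)-7-(benzyloxy)-2-[4-(benzyloxy)phenyl]chroman-4-yl}acetate (2,4-cis) | COC(=O)C[C@H]1C[C@@H](c2ccc(OCc3ccccc3)cc2)Oc2cc(OCc3ccccc3)ccc21 | intermediate
9 | lithium enolate of 8 | [Li+].COC([O-])=C[C@H]1C[C@@H](c2ccc(OCc3ccccc3)cc2)Oc2cc(OCc3ccccc3)ccc21 | intermediate
10 | methyl 2-{(2S,4R)-7-(benzyloxy)-2-[4-(benzyloxy)phenyl]chroman-4-yl}-3-oxobutanoate, epimers at chain C2 | COC(=O)C(C(C)=O)[C@H]1C[C@@H](c2ccc(OCc3ccccc3)cc2)Oc2cc(OCc3ccccc3)ccc21 | intermediate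
11 | dilithio C2,C4-dianion of 10 | [Li+].[Li+].COC([O-])=C(C(=C)[O-])[C@H]1C[C@@H](c2ccc(OCc3ccccc3)cc2)Oc2cc(OCc3ccccc3)ccc21 | intermediate
12 | methyl 2-{(2S,4R)-7-(benzyloxy)-2-[4-(benzyloxy)phenyl]chroman-4-yl}-3,5-dioxohexanoate, epimers at chain C2 | COC(=O)C(C(=O)CC(C)=O)[C@H]1C[C@@H](c2ccc(OCc3ccccc3)cc2)Oc2cc(OCc3ccccc3)ccc21 | intermediate
13 | 9-phenylnonanoic acid | OC(=O)CCCCCCCCc1ccccc1 | starting material
14 | 1-(imidazol-1-yl)-9-phenylnonan-1-one | O=C(CCCCCCCCc1ccccc1)n1ccnc1 | intermediate
15 | N-methoxy-N-methyl-9-phenylnonanamide | CON(C)C(=O)CCCCCCCCc1ccccc1 | intermediate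
16 | trilithio C2,C4,C6-trianion of 12 | [Li+].[Li+].[Li+].COC([O-])=C(C([O-])=CC(=C)[O-])[C@H]1C[C@@H](c2ccc(OCc3ccccc3)cc2)Oc2cc(OCc3ccccc3)ccc21 | intermediate
17 | methyl 2-{(2S,4R)-7-(benzyloxy)-2-[4-(benzyloxy)phenyl]chroman-4-yl}-3,5,7-trioxo-15-phenylpentadecanoate, epimers at chain C2 | COC(=O)C(C(=O)CC(=O)CC(=O)CCCCCCCCc1ccccc1)[C@H]1C[C@@H](c2ccc(OCc3ccccc3)cc2)Oc2cc(OCc3ccccc3)ccc21 | intermediate
18 | 2-{(2S,4R)-7-(benzyloxy)-2-[4-(benzyloxy)phenyl]chroman-4-yl}-4-(9-phenylnonanoyl)cyclohexane-1,3,5-trione | O=C(CCCCCCCCc1ccccc1)C1C(=O)CC(=O)C([C@H]2C[C@@H](c3ccc(OCc4ccccc4)cc3)Oc3cc(OCc4ccccc4)ccc32)C1=O | intermediate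
19 | 1-{3-[(2S,4S)-7-(benzyloxy)-2-[4-(benzyloxy)phenyl]chroman-4-yl]-2,4,6-trihydroxyphenyl}-9-phenylnonan-1-one | O=C(CCCCCCCCc1ccccc1)c1c(O)cc(O)c([C@H]2C[C@@H](c3ccc(OCc4ccccc4)cc3)Oc3cc(OCc4ccccc4)ccc32)c1O | intermediate
20 | 1-{2,4,6-trihydroxy-3-[(2S,4S)-7-hydroxy-2-(4-hydroxyphenyl)chroman-4-yl]phenyl}-9-phenylnonan-1-one | O=C(CCCCCCCCc1ccccc1)c1c(O)cc(O)c([C@H]2C[C@@H](c3ccc(O)cc3)Oc3cc(O)ccc32)c1O | target

## Step count and risks

Total step count: 10. Longest linear sequence: 9 (steps 1–6 and 8–10); step 7 is a one‑step side branch.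

**Step 9 (Claisen closure).**
- Risk: closure at the hindered ester may be slow. Methoxide‑induced retro‑Claisen fragmentation of the polycarbonyl chain, or lactonisation that does not reopen, could then consume the material.
- Fallback: the arene is bought instead of built. Setting out from 4, NaBH4 in MeOH–THF at 0 °C should give (2S,4S)-7-(benzyloxy)-2-[4-(benzyloxy)phenyl]chroman-4-ol F1. Phloroglucinol is C‑acylated with 13 (BF3·OEt2, 80 °C, Friedel–Crafts acylation) to 1-(2,4,6-trihydroxyphenyl)-9-phenylnonan-1-one F2. Acid‑catalysed benzylic Friedel–Crafts alkylation of F2 by F1 (cat. TsOH, dioxane, 25 °C) then joins flavan C4 to either of the two equivalent free ring positions. This comes back to the route at 19, which has to be separated from the (2S,4R) C4 epimer of 19 F3. The price is weak face selectivity in attack on the planar C4 cation.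

**Step 8 (trianion acylation).**
- Risk: the third deprotonation of a hindered, poorly soluble polyanion may be incomplete. Proton transfer from the α‑methylene of the amide, or premature attack of C6 on the ester, are further failure modes.
- Fallback: the ester end is masked as a lactone. Setting out from 12, DBU in refluxing toluene should lactonise the 3,5‑dioxo ester to 3-{(2S,4S)-7-(benzyloxy)-2-[4-(benzyloxy)phenyl]chroman-4-yl}-4-hydroxy-6-methyl-2H-pyran-2-one F4. Only two equivalents of LiN(iPr)2 are then needed to form the O,6‑CH2 dianion. This dianion is acylated at the 6‑methyl carbon by 15 to give 3-{(2S,4S)-7-(benzyloxy)-2-[4-(benzyloxy)phenyl]chroman-4-yl}-4-hydroxy-6-(2-oxo-10-phenyldecyl)-2H-pyran-2-one F5. Mg(OMe)2 in MeOH opens the lactone by methanolysis and so comes back to the route at 17, formed in the flask of step 9.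

**Step 4 (ionic deoxygenation).**
- Risk: hydride transfer may show poor facial selectivity. The cation may lose a proton to give a conjugated ester that is slow to re‑enter the cation. Acid may also ionise the C2–O1 bond, which would erode the C2 configuration or lead to over‑reduction.
- Fallback: C4 is set on a metal surface instead of by hydride capture. Setting out from 7, MsCl/Et3N in CH2Cl2 at 0 °C dehydrates the carbinol to methyl 2-{(2S)-7-(benzyloxy)-2-[4-(benzyloxy)phenyl]-2H-chromen-4-yl}acetate F6. This is the endocyclic alkene, favoured because it is free of peri strain with C5–H, and it is purified with exclusion of light. Hydrogenation over 10% Pd/C poisoned with 2,2'-bipyridyl (H2 1 atm, MeOH–THF) keeps the aryl benzyl ethers. Hydrogen should add to C3=C4 from the face opposite ring B, which gives the 2,4‑cis ester and comes back to the route at 8.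

## Further compounds

F1 | step 9 | (2S,4S)-7-(benzyloxy)-2-[4-(benzyloxy)phenyl]chroman-4-ol | O[C@H]1C[C@@H](c2ccc(OCc3ccccc3)cc2)Oc2cc(OCc3ccccc3)ccc21
F2 | step 9 | 1-(2,4,6-trihydroxyphenyl)-9-phenylnonan-1-one | O=C(CCCCCCCCc1ccccc1)c1c(O)cc(O)cc1O
F3 | step 9 | (2S,4R) C4 epimer of 19 | O=C(CCCCCCCCc1ccccc1)c1c(O)cc(O)c([C@@H]2C[C@@H](c3ccc(OCc4ccccc4)cc3)Oc3cc(OCc4ccccc4)ccc32)c1O
F4 | step 8 | 3-{(2S,4S)-7-(benzyloxy)-2-[4-(benzyloxy)phenyl]chroman-4-yl}-4-hydroxy-6-methyl-2H-pyran-2-one | CC1=CC(O)=C([C@H]2C[C@@H](c3ccc(OCc4ccccc4)cc3)Oc3cc(OCc4ccccc4)ccc32)C(=O)O1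
F5 | step 8 | 3-{(2S,4S)-7-(benzyloxy)-2-[4-(benzyloxy)phenyl]chroman-4-yl}-4-hydroxy-6-(2-oxo-10-phenyldecyl)-2H-pyran-2-one | O=C(CCCCCCCCc1ccccc1)CC1=CC(O)=C([C@H]2C[C@@H](c3ccc(OCc4ccccc4)cc3)Oc3cc(OCc4ccccc4)ccc32)C(=O)O1
F6 | step 4 | methyl 2-{(2S)-7-(benzyloxy)-2-[4-(benzyloxy)phenyl]-2H-chromen-4-yl}acetate | COC(=O)CC1=C[C@@H](c2ccc(OCc3ccccc3)cc2)Oc2cc(OCc3ccccc3)ccc21
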